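The target is cut at the two diarylmethane bonds on the side of the para-hydroxyphenyl rings C and D, so both methylenes stay on ring A. This uses the fact that the carbons on C2 and C6 of ring A each lie para to an oxygen (C5 OMe, C3 OH) and flank the C1 arylethyl chain, the two sites where a 5-alkylresorcinol diether takes electrophiles. The precursor 12 is the benzyl-protected bibenzyl carrying a CH2OCO2Me group on C2 and on C6. In one operation the key step couples both benzylic carbonates with 4-(benzyloxy)phenylboronic acid 13 under palladium catalysis and completes the carbon skeleton as 14.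

Key step: step 8

Remark on the chemistry: ring A is numbered C1 (2-arylethyl), C2 and C6 (benzyl-bearing), C3 (OH), C4 (H), C5 (OMe); ring B is the 3-oxygenated phenyl ring of the bibenzyl; rings C and D are the two 4-oxygenated phenyl rings.

Remark on the chemistry: the one-carbon groups on C2 and C6 are brought in through a 2,6-dibromide and not by twofold electrophilic formylation, because a ring that already carries one formyl group would take a second one only slowly and in competition with ring B, whereas a first bromine lowers the reactivity of ring A only slightly; the bibenzyl is assembled by a B-alkyl coupling so that no alkene has to be hydrogenated beside benzyl ethers.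

Step 1
Reactants: 1 3-bromo-5-methoxyphenol
Product: 2 1-(benzyloxy)-3-bromo-5-methoxybenzene
Conditions: BnBr, K2CO3, DMF, rt
Reagents that add atoms: benzyl bromide, BrCc1ccccc1
Why: Williamson ether synthesis of a phenoxide with a benzylic bromide is dependable, and the aryl bromide is inert to these conditions.

Step 2
Reactants: 3 3-(benzyloxy)benzaldehyde
Product: 4 1-(benzyloxy)-3-ethenylbenzene (3-(benzyloxy)styrene)
Conditions: Ph3PCH3Br, KOt-Bu, THF, 0 °C to rt
Reagents that add atoms: methyltriphenylphosphonium bromide, C[P+](c1ccccc1)(c1ccccc1)c1ccccc1.[Br-]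
Why: Wittig methylenation of an aromatic aldehyde with the non-stabilised ylide should proceed cleanly and leaves the aryl benzyl ether untouched.

Step 3
Reactants: 4 1-(benzyloxy)-3-ethenylbenzene; 2 1-(benzyloxy)-3-bromo-5-methoxybenzene
Product: 6 1-(benzyloxy)-3-{2-[3-(benzyloxy)phenyl]ethyl}-5-methoxybenzene (protected bibenzyl), via alkylborane 5 (not isolated)
Conditions: 9-BBN, THF, 0 °C to rt; then 2, PdCl2(dppf) (3 mol%), 3 M aq. NaOH, THF, 65 °C
Reagents that add atoms: none
Why: Hydroboration of the styrene with 9-BBN places boron on the terminal carbon, and the B-alkyl Suzuki–Miyaura coupling of the resulting primary alkylborane with the aryl bromide forms the C1–CH2 bond, so the two-carbon bridge arrives saturated and the benzyl ethers never meet hydrogen.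

Step 4
Reactants: 6 1-(benzyloxy)-3-{2-[3-(benzyloxy)phenyl]ethyl}-5-methoxybenzene
Product: 7 1-(benzyloxy)-2,4-dibromo-3-{2-[3-(benzyloxy)phenyl]ethyl}-5-methoxybenzene (bromine on C2 and C6 of ring A)
Conditions: NBS (2.05 equiv), MeCN, 0 °C to rt, dark
Reagents that add atoms: N-bromosuccinimide, O=C1CCC(=O)N1Br
Why: In this electrophilic aromatic bromination a 5-alkylresorcinol diether is attacked at the two positions that flank the alkyl group, each para to one alkoxy group and ortho to the other, and not at C4 between the oxygens, and ring A with two alkoxy donors should stay well ahead of the mono-alkoxy ring B even after the first bromine is in place.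

Step 5
Reactants: 7 1-(benzyloxy)-2,4-dibromo-3-{2-[3-(benzyloxy)phenyl]ethyl}-5-methoxybenzene
Product: 10 4-(benzyloxy)-2-{2-[3-(benzyloxy)phenyl]ethyl}-6-methoxybenzene-1,3-dicarbaldehyde, via dilithio arene 8 (not isolated), via bis(hemiaminolate) 9 (not isolated)
Conditions: t-BuLi (4.2 equiv), THF, −78 °C; DMF, −78 °C to rt; H2O
Reagents that add atoms: N,N-dimethylformamide, CN(C)C=O
Why: Twofold bromine–lithium exchange with t-BuLi (two equivalents per bromine, the second destroying the tert-butyl bromide formed) is fast at low temperature, and formylation of the aryllithium with DMF stops at the hemiaminolate, which gives the aldehyde only on aqueous quench.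

Step 6
Reactants: 10 4-(benzyloxy)-2-{2-[3-(benzyloxy)phenyl]ethyl}-6-methoxybenzene-1,3-dicarbaldehyde
Product: 11 [4-(benzyloxy)-2-{2-[3-(benzyloxy)phenyl]ethyl}-6-methoxy-1,3-phenylene]dimethanol
Conditions: NaBH4, THF/MeOH, 0 °C
Reagents that add atoms: none
Why: Borohydride reduction of aromatic aldehydes to primary alcohols is selective, and the ethers and arenes are inert to it.

Step 7
Reactants: 11 [4-(benzyloxy)-2-{2-[3-(benzyloxy)phenyl]ethyl}-6-methoxy-1,3-phenylene]dimethanol
Product: 12 [4-(benzyloxy)-2-{2-[3-(benzyloxy)phenyl]ethyl}-6-methoxy-1,3-phenylene]bis(methylene) dimethyl biscarbonate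
Conditions: ClCO2Me, pyridine, DMAP (cat.), CH2Cl2, 0 °C
Reagents that add atoms: methyl chloroformate, COC(=O)Cl
Why: O-acylation of the two primary alcohols with a chloroformate under cold basic conditions should give the carbonates without ionising the electron-rich benzylic C–O bonds, which are acid-sensitive.

Step 8
Reactants: 12 [4-(benzyloxy)-2-{2-[3-(benzyloxy)phenyl]ethyl}-6-methoxy-1,3-phenylene]bis(methylene) dimethyl biscarbonate; 13 4-(benzyloxy)phenylboronic acid
Product: 14 1-(benzyloxy)-2,4-bis[4-(benzyloxy)benzyl]-3-{2-[3-(benzyloxy)phenyl]ethyl}-5-methoxybenzene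
Conditions: 13 (3 equiv), [Pd(η3-C3H5)Cl]2 (5 mol%), Ph2P(CH2)5PPh2 (11 mol%), DMF, 80 °C, Ar
Reagents that add atoms: none
Why: Zerovalent palladium, formed from [Pd(η3-C3H5)Cl]2 and the wide-bite-angle diphosphine, displaces each carbonate from its benzylic carbon, carbon dioxide is lost and a methoxo(eta-3-benzyl)palladium species results, whose methoxide takes up the arylboronic acid 13 without added base before reductive elimination releases the diarylmethane. The closest known reaction type is the Suzuki–Miyaura coupling of benzylic carbonates with arylboronic acids, run here twice on one molecule. No ring is closed and no stereocentre is formed. Each reacting carbon is a primary CH2 on C2 or C6 of ring A, para to an ether oxygen (C5 OMe for the C2 arm, C3 OBn for the C6 arm), which eases ionisation and keeps the bond-forming site outside the crowded C1/C2/C6 region. The step needs site selectivity only: both bonds must form at the exocyclic methylene carbons and at C4 of each incoming ring, and this is fixed by the position of the carbonates in 12 and of boron in 13, while the neutral medium leaves the four benzyl ethers and the methyl ether alone.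

Step 9
Reactants: 14 1-(benzyloxy)-2,4-bis[4-(benzyloxy)benzyl]-3-{2-[3-(benzyloxy)phenyl]ethyl}-5-methoxybenzene
Product: 15 2,4-bis(4-hydroxybenzyl)-3-[2-(3-hydroxyphenyl)ethyl]-5-methoxyphenol (target)
Conditions: H2 (1 atm), 10% Pd/C, EtOAc/MeOH, rt
Reagents that add atoms: none
Why: Catalytic hydrogenolysis should cleave all four aryl benzyl ethers in one operation, while the diarylmethane and bibenzyl C–C bonds and the aryl methyl ether are stable at ambient pressure and temperature.

Compound list
1 | 3-bromo-5-methoxyphenol | COc1cc(O)cc(Br)c1 | starting material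
2 | 1-(benzyloxy)-3-bromo-5-methoxybenzene | COc1cc(Br)cc(OCc2ccccc2)c1 | intermediate
3 | 3-(benzyloxy)benzaldehyde | O=Cc1cccc(OCc2ccccc2)c1 | starting material
4 | 1-(benzyloxy)-3-ethenylbenzene | C=Cc1cccc(OCc2ccccc2)c1 | intermediate
5 | 9-{2-[3-(benzyloxy)phenyl]ethyl}-9-borabicyclo[3.3.1]nonane (not isolated) | c1ccc(COc2cccc(CCB3C4CCCC3CCC4)c2)cc1 | intermediate
6 | 1-(benzyloxy)-3-{2-[3-(benzyloxy)phenyl]ethyl}-5-methoxybenzene | COc1cc(OCc2ccccc2)cc(CCc2cccc(OCc3ccccc3)c2)c1 | intermediate
7 | 1-(benzyloxy)-2,4-dibromo-3-{2-[3-(benzyloxy)phenyl]ethyl}-5-methoxybenzene | COc1cc(OCc2ccccc2)c(Br)c(CCc2cccc(OCc3ccccc3)c2)c1Br | intermediate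
8 | ring A 2,6-dilithio arene derived from 7 (not isolated) | COc1cc(OCc2ccccc2)c([Li])c(CCc2cccc(OCc3ccccc3)c2)c1[Li] | intermediate
9 | bis(lithium hemiaminolate) from 8 and DMF (not isolated, mixture of diastereomers) | COc1cc(OCc2ccccc2)c(C(O[Li])N(C)C)c(CCc2cccc(OCc3ccccc3)c2)c1C(O[Li])N(C)C | intermediate
10 | 4-(benzyloxy)-2-{2-[3-(benzyloxy)phenyl]ethyl}-6-methoxybenzene-1,3-dicarbaldehyde | COc1cc(OCc2ccccc2)c(C=O)c(CCc2cccc(OCc3ccccc3)c2)c1C=O | intermediate
11 | [4-(benzyloxy)-2-{2-[3-(benzyloxy)phenyl]ethyl}-6-methoxy-1,3-phenylene]dimethanol | COc1cc(OCc2ccccc2)c(CO)c(CCc2cccc(OCc3ccccc3)c2)c1CO | intermediate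
12 | [4-(benzyloxy)-2-{2-[3-(benzyloxy)phenyl]ethyl}-6-methoxy-1,3-phenylene]bis(methylene) dimethyl biscarbonate | COC(=O)OCc1c(OCc2ccccc2)cc(OC)c(COC(=O)OC)c1CCc1cccc(OCc2ccccc2)c1 | intermediate
13 | 4-(benzyloxy)phenylboronic acid | OB(O)c1ccc(OCc2ccccc2)cc1 | starting material
14 | 1-(benzyloxy)-2,4-bis[4-(benzyloxy)benzyl]-3-{2-[3-(benzyloxy)phenyl]ethyl}-5-methoxybenzene | COc1cc(OCc2ccccc2)c(Cc2ccc(OCc3ccccc3)cc2)c(CCc2cccc(OCc3ccccc3)c2)c1Cc1ccc(OCc2ccccc2)cc1 | intermediate
15 | 2,4-bis(4-hydroxybenzyl)-3-[2-(3-hydroxyphenyl)ethyl]-5-methoxyphenol | COc1cc(O)c(Cc2ccc(O)cc2)c(CCc2cccc(O)c2)c1Cc1ccc(O)cc1 | target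

Total step count: 9
Longest linear sequence: 8 steps (3 → 4 → 6 → 7 → 10 → 11 → 12 → 14 → 15; the branch from 1 through 2 is equally long)

Steps most likely to fail

Step 8. The second coupling may stall on the crowded ring. The benzylpalladium intermediate may be captured by methoxide. The electron-rich benzylic carbonate may ionise and alkylate C4 of ring A or ring B of another molecule, and the boronic acid may be lost by protodeboronation. The fallback forms the same two bonds by carbonyl addition and sets out from dialdehyde 10. Addition of 4-(benzyloxy)phenylmagnesium bromide (4-BnOC6H4MgBr, 3 equiv, THF, 0 °C) should give the bis(diarylmethanol) F1 as a mixture of diastereomers. Ionic hydrogenation of the doubly benzylic, donor-stabilised carbinols (Et3SiH, CF3CO2H, CH2Cl2, −20 to 0 °C) removes both hydroxyl groups and both stereocentres and comes back to the route at 14.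

Step 5. The second bromine–lithium exchange may remain incomplete, or the aryllithium may be quenched by proton transfer from a benzylic OCH2 group, which would leave mono-aldehyde or rearranged material. The fallback avoids organolithium species and sets out from dibromide 7. Twofold Suzuki–Miyaura vinylation (CH2=CHBF3K, Pd(OAc)2, SPhos, K3PO4, toluene/H2O, 90 °C) should give the 2,6-divinyl bibenzyl F2. Lemieux–Johnson cleavage of both vinyl groups (OsO4 cat., NaIO4, 2,6-lutidine, dioxane/H2O, rt) comes back to the route at 10.

Step 4. Bromination may stray to C4 of ring A or to the position para to oxygen on ring B once the first bromine is in place. The fallback brominates ring A before ring B is attached and sets out from aryl bromide 2. Bromine–lithium exchange and formylation (n-BuLi, THF, −78 °C, then DMF) give 3-(benzyloxy)-5-methoxybenzaldehyde F3. Dibromination of this ring alone (Br2, NaOAc, AcOH, rt) gives 3-(benzyloxy)-2,6-dibromo-5-methoxybenzaldehyde F4. Commercial 3-(benzyloxy)benzyl bromide and P(OEt)3 (130 °C, Michaelis–Arbuzov) give diethyl [3-(benzyloxy)benzyl]phosphonate F5. Horner–Wadsworth–Emmons olefination of F4 with F5 (NaH, THF, 0 °C to rt) gives the (E)-2,6-dibromostilbene F6. Diimide reduction of the alkene (TsNHNH2, NaOAc, THF/H2O, reflux), which spares aryl bromides and benzyl ethers, comes back to the route at 7.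

Further compounds
F1 | step 8 | [4-(benzyloxy)-2-{2-[3-(benzyloxy)phenyl]ethyl}-6-methoxy-1,3-phenylene]bis{[4-(benzyloxy)phenyl]methanol}, mixture of diastereomers | COc1cc(OCc2ccccc2)c(C(O)c2ccc(OCc3ccccc3)cc2)c(CCc2cccc(OCc3ccccc3)c2)c1C(O)c1ccc(OCc2ccccc2)cc1
F2 | step 5 | 1-(benzyloxy)-3-{2-[3-(benzyloxy)phenyl]ethyl}-2,4-diethenyl-5-methoxybenzene | COc1cc(OCc2ccccc2)c(C=C)c(CCc2cccc(OCc3ccccc3)c2)c1C=C
F3 | step 4 | 3-(benzyloxy)-5-methoxybenzaldehyde | COc1cc(C=O)cc(OCc2ccccc2)c1
F4 | step 4 | 3-(benzyloxy)-2,6-dibromo-5-methoxybenzaldehyde | COc1cc(OCc2ccccc2)c(Br)c(C=O)c1Br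
F5 | step 4 | diethyl [3-(benzyloxy)benzyl]phosphonate | CCOP(=O)(Cc1cccc(OCc2ccccc2)c1)OCC
F6 | step 4 | 1-(benzyloxy)-2,4-dibromo-3-{(E)-2-[3-(benzyloxy)phenyl]ethenyl}-5-methoxybenzene | COc1cc(OCc2ccccc2)c(Br)c(/C=C/c2cccc(OCc3ccccc3)c2)c1Br
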